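## Retrosynthetic overview

1. Cordycicadin C ⇒ a ten-membered γ-hydroxy-(E)-enone lactone plus a pyranyl β-keto ester; Michael addition at C5, γ-lactonisation on O4 and dehydrative closure of the tetrahydrofuran enol ether are done last, in one flask.
2. The ten-membered lactone ⇒ a hydroxy β-lactone by strain-release ring expansion (four → ten ring atoms, acyl transfer from O4 to O10); the β-lactone ⇒ cross-metathesis of (S)-4-vinyl-β-lactone (acrolein + acetyl chloride) with (R)-6-hydroxyhept-1-en-3-one ((R)-γ-valerolactone + vinylmagnesium bromide).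
3. The pyranyl β-keto ester ⇒ Achmatowicz ring expansion (furan → pyranone) of an (S)-furyl carbinol, then Kishi reduction, hydrogenation and axial-selective ketone reduction; the carbinol ⇒ vinylogous aldol of 5-methylfurfural with the bis-silyl dienolate of methyl acetoacetate.
4. Ring order: tetrahydropyran (from the furan) → β-lactone → ten-membered lactone → γ-butyrolactone → tetrahydrofuran.

Assumption: locants O1, C2–C10 refer to the ten-membered lactone (methyl on C10), primed locants to the furo[3,2-b]pyran unit; the six starting materials are catalogue compounds.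

## Route

Step 1
Reactants: 1 methyl 3-oxobutanoate (methyl acetoacetate)
Product: 3 (1Z)-1-methoxy-1,3-bis[(trimethylsilyl)oxy]buta-1,3-diene, via silyl enol ether 2 (not isolated)
Conditions: Me3SiCl, Et3N, hexane, 25 °C; then LiN(iPr)2, THF, −78 °C; Me3SiCl, −78 → 0 °C
Reagents that add atoms: chlorotrimethylsilane, C[Si](C)(C)Cl
Why: Two consecutive O-silylations (enol silylation, then γ-deprotonation and silylation of the ester enolate) give the bis-silyl dienol ether that serves as vinylogous Mukaiyama donor; no stereocentre is formed and the diene geometry is of no consequence.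

Step 2
Reactants: 3 (1Z)-1-methoxy-1,3-bis[(trimethylsilyl)oxy]buta-1,3-diene; 4 5-methylfuran-2-carbaldehyde
Product: 6 methyl (5S)-5-hydroxy-5-(5-methylfuran-2-yl)-3-oxopentanoate, via silylated aldol adduct 5 (not isolated)
Conditions: Ti(OiPr)4 (10 mol %), (S)-BINOL (10 mol %), 4 Å MS, THF, −78 → 25 °C; then CF3CO2H, THF/H2O, 0 °C
Reagents that add atoms: none
Why: Catalytic asymmetric vinylogous Mukaiyama aldol reaction in which the BINOL–Ti(OiPr)4 complex directs the diene terminus to the Si face of the aldehyde, setting the (S)-carbinol (the future C3a'), after which acid removes both silyl groups.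

Step 3
Reactants: 6 methyl (5S)-5-hydroxy-5-(5-methylfuran-2-yl)-3-oxopentanoate
Product: 8 methyl 4-[(2S,6R)-6-methyl-3-oxo-3,6-dihydro-2H-pyran-2-yl]-3-oxobutanoate, via Achmatowicz hemiketal 7 (not isolated)
Conditions: mCPBA (1.05 equiv), CH2Cl2, 0 °C; then Et3SiH (3 equiv), CF3CO2H (5 equiv), −40 → 0 °C
Reagents that add atoms: 3-chloroperoxybenzoic acid (mCPBA), OOC(=O)c1cccc(Cl)c1
Why: Achmatowicz rearrangement, an oxidative furan-to-pyranone ring expansion in which the carbinol oxygen becomes the ring oxygen with retention at C2, followed by Kishi reduction in which Et3SiH adds axially to the oxocarbenium ion anti to the C2 substituent to give the 2,6-cis (6R) dihydropyranone (the future C5').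

Step 4
Reactants: 8 methyl 4-[(2S,6R)-6-methyl-3-oxo-3,6-dihydro-2H-pyran-2-yl]-3-oxobutanoate
Product: 9 methyl 4-[(2S,6R)-6-methyl-3-oxooxan-2-yl]-3-oxobutanoate
Conditions: H2 (1 atm), 10% Pd/C, EtOAc, 25 °C
Reagents that add atoms: none
Why: Catalytic hydrogenation over palladium on carbon saturates only the enone C=C bond and leaves both ketones, the ester and the two stereocentres untouched.

Step 5
Reactants: 9 methyl 4-[(2S,6R)-6-methyl-3-oxooxan-2-yl]-3-oxobutanoate
Product: 11 methyl 4-[(2S,3S,6R)-3-hydroxy-6-methyloxan-2-yl]-3-oxobutanoate, via sodium enolate 10 (not isolated)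
Conditions: NaH (1.05 equiv), THF, 0 °C; then LiBH(s-Bu)3 (1.2 equiv), −78 °C; AcOH
Reagents that add atoms: none
Why: With the β-keto ester masked as its sodium enolate, the bulky borohydride reduces only the ring ketone by equatorial attack on the chair with both substituents equatorial, giving the axial (3S) alcohol cis to the C2 side chain (diastereoselective bulky-hydride ketone reduction; the future C7a').

Step 6
Reactants: 12 (5R)-5-methyloxolan-2-one; 13 ethenylmagnesium bromide
Product: 15 (6R)-6-hydroxyhept-1-en-3-one, via bromomagnesium lactolate 14 (not isolated)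
Conditions: THF, −78 °C (1.05 equiv of 13); AcOH, −78 °C
Reagents that add atoms: none
Why: Grignard addition to the lactone stops at the tetrahedral magnesium lactolate at −78 °C, so a cold acidic quench gives the hydroxy vinyl ketone without over-addition, and the C10 stereocentre is carried over unchanged from the lactone.

Step 7
Reactants: 16 prop-2-enal (acrolein); 17 acetyl chloride
Product: 19 (4S)-4-ethenyloxetan-2-one, via ketene 18 (not isolated)
Conditions: O-trimethylsilylquinidine (10 mol %), LiClO4 (50 mol %), iPr2NEt (2.5 equiv), CH2Cl2/Et2O, −78 °C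
Reagents that add atoms: none
Why: Cinchona-alkaloid/LiClO4-catalysed ketene–aldehyde cyclocondensation (Wynberg–Nelson type, a stepwise aldol–lactonisation of the ammonium enolate) in which the silylated alkaloid directs attack on the Si face of acrolein and so sets the (4S) centre, the future C4.

Step 8
Reactants: 15 (6R)-6-hydroxyhept-1-en-3-one; 19 (4S)-4-ethenyloxetan-2-one
Product: 20 (4S)-4-[(1E,6R)-6-hydroxy-3-oxohept-1-en-1-yl]oxetan-2-one
Conditions: second-generation Hoveyda–Grubbs catalyst RuCl2(H2IMes)(=CH-C6H4-2-OiPr) (5 mol %), 19 (3 equiv), CH2Cl2, 40 °C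
Reagents that add atoms: none
Why: Olefin cross-metathesis between the electron-poor vinyl ketone and an excess of the allylic β-lactone olefin gives the (E)-enone selectively, the strained lactone and the free alcohol being inert to the ruthenium carbene.

Step 9
Reactants: 20 (4S)-4-[(1E,6R)-6-hydroxy-3-oxohept-1-en-1-yl]oxetan-2-one
Product: 21 (4S,5E,10R)-4-hydroxy-10-methyl-3,4,9,10-tetrahydro-2H-oxecine-2,7(8H)-dione
Conditions: Bu2SnO (20 mol %), toluene, 80 °C, slow addition of 20 to a final 1 mM
Reagents that add atoms: none
Why: Proposed new method: tin-alkoxide-templated strain-release translactonisation, in which Bu2SnO turns the C10 hydroxyl into a stannyl alkoxide that coordinates the β-lactone carbonyl and cleaves its acyl–oxygen bond intramolecularly, so that roughly 20 kcal/mol of four-ring strain pays for the ten-membered ring and C4–OH is released with retention because the C4–O bond is never broken; the closest known reactions are tin-catalysed alcoholysis and coordination–insertion ring-opening of β-lactones and Bu2SnO-templated macrolactonisation of hydroxy acids.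

Step 10
Reactants: 11 methyl 4-[(2S,3S,6R)-3-hydroxy-6-methyloxan-2-yl]-3-oxobutanoate; 21 (4S,5E,10R)-4-hydroxy-10-methyl-3,4,9,10-tetrahydro-2H-oxecine-2,7(8H)-dione
Product: 24 cordycicadin C, via Michael adduct 22 (not isolated), via acyl lactone 23 (not isolated)
Conditions: 11 (1.2 equiv), Cs2CO3 (10 mol %), THF, 0 → 25 °C; then TsOH·H2O (40 mol %), 4 Å MS, toluene, 50 °C
Reagents that add atoms: none
Why: Base-catalysed Michael addition of the β-keto ester to the macrocyclic (E)-enone from the open face anti to the ring C3–C4 bond with H-4 outside and OH-4 inside (Felkin-type) sets C5 as (S), the neighbouring C4 hydroxyl then closes the cis-fused γ-lactone on the methyl ester, and acid-catalysed hemiketalisation–dehydration of the γ-hydroxy ketone (Langer-type 2-alkylidenetetrahydrofuran formation) gives the thermodynamically preferred (E) enol ether with the ring oxygen anti to the lactone carbonyl.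

## Compound list

1 | methyl 3-oxobutanoate (methyl acetoacetate) | COC(=O)CC(C)=O | starting material
2 | methyl (2E)-3-[(trimethylsilyl)oxy]but-2-enoate (not isolated) | COC(=O)/C=C(/O[Si](C)(C)C)C | intermediate
3 | (1Z)-1-methoxy-1,3-bis[(trimethylsilyl)oxy]buta-1,3-diene | CO\C(O[Si](C)(C)C)=C\C(=C)O[Si](C)(C)C | intermediate
4 | 5-methylfuran-2-carbaldehyde | Cc1ccc(C=O)o1 | starting material
5 | methyl (2Z,5S)-5-(5-methylfuran-2-yl)-3,5-bis[(trimethylsilyl)oxy]pent-2-enoate (not isolated) | COC(=O)/C=C(\O[Si](C)(C)C)C[C@H](O[Si](C)(C)C)c1ccc(C)o1 | intermediate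
6 | methyl (5S)-5-hydroxy-5-(5-methylfuran-2-yl)-3-oxopentanoate | COC(=O)CC(=O)C[C@H](O)c1ccc(C)o1 | intermediate
7 | methyl 4-[(2S)-6-hydroxy-6-methyl-3-oxo-3,6-dihydro-2H-pyran-2-yl]-3-oxobutanoate (both C6 anomers, not isolated) | COC(=O)CC(=O)C[C@@H]1OC(C)(O)C=CC1=O | intermediate
8 | methyl 4-[(2S,6R)-6-methyl-3-oxo-3,6-dihydro-2H-pyran-2-yl]-3-oxobutanoate | COC(=O)CC(=O)C[C@@H]1O[C@H](C)C=CC1=O | intermediate
9 | methyl 4-[(2S,6R)-6-methyl-3-oxooxan-2-yl]-3-oxobutanoate | COC(=O)CC(=O)C[C@@H]1O[C@H](C)CCC1=O | intermediate
10 | sodium (2Z)-4-methoxy-1-[(2S,6R)-6-methyl-3-oxooxan-2-yl]-4-oxobut-2-en-2-olate (not isolated) | COC(=O)/C=C(\[O-])C[C@@H]1O[C@H](C)CCC1=O.[Na+] | intermediate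
11 | methyl 4-[(2S,3S,6R)-3-hydroxy-6-methyloxan-2-yl]-3-oxobutanoate (in equilibrium with its cyclic hemiketal) | COC(=O)CC(=O)C[C@@H]1O[C@H](C)CC[C@@H]1O | intermediate
12 | (5R)-5-methyloxolan-2-one ((R)-γ-valerolactone) | C[C@@H]1CCC(=O)O1 | starting material
13 | ethenylmagnesium bromide | C=C[Mg]Br | starting material
14 | bromomagnesium (5R)-2-ethenyl-5-methyloxolan-2-olate (not isolated) | C[C@@H]1CCC(C=C)(O[Mg]Br)O1 | intermediate
15 | (6R)-6-hydroxyhept-1-en-3-one (in equilibrium with its lactol) | C[C@@H](O)CCC(=O)C=C | intermediate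
16 | prop-2-enal (acrolein) | C=CC=O | starting material
17 | acetyl chloride | CC(=O)Cl | starting material
18 | ethenone (ketene, not isolated) | C=C=O | intermediate
19 | (4S)-4-ethenyloxetan-2-one | C=C[C@@H]1CC(=O)O1 | intermediate
20 | (4S)-4-[(1E,6R)-6-hydroxy-3-oxohept-1-en-1-yl]oxetan-2-one | C[C@@H](O)CCC(=O)/C=C/[C@@H]1CC(=O)O1 | intermediate
21 | (4S,5E,10R)-4-hydroxy-10-methyl-3,4,9,10-tetrahydro-2H-oxecine-2,7(8H)-dione | C[C@@H]1CCC(=O)/C=C/[C@@H](O)CC(=O)O1 | intermediate
22 | methyl 2-[(4S,5S,10R)-4-hydroxy-10-methyl-2,7-dioxooxecan-5-yl]-4-[(2S,3S,6R)-3-hydroxy-6-methyloxan-2-yl]-3-oxobutanoate (C2 epimers, not isolated) | C[C@@H]1CCC(=O)C[C@@H](C(C(=O)OC)C(=O)C[C@@H]2O[C@H](C)CC[C@@H]2O)[C@@H](O)CC(=O)O1 | intermediate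
23 | γ-lactone of 22 between O4 and the ester carbonyl: (4S,5S,10R)-ten-membered keto lactone cis-fused at C4–C5 to a γ-butyrolactone whose α-carbon carries the [(2S,3S,6R)-3-hydroxy-6-methyloxan-2-yl]acetyl group (not isolated) | C[C@@H]1CCC(=O)C[C@H]2C(C(=O)C[C@@H]3O[C@H](C)CC[C@@H]3O)C(=O)O[C@H]2CC(=O)O1 | intermediate
24 | cordycicadin C | C[C@@H]1CCC(=O)C[C@H]2/C(=C3/C[C@@H]4O[C@H](C)CC[C@@H]4O3)C(=O)O[C@H]2CC(=O)O1 | target

## Step count and risks

Total steps: 10. Longest linear sequence: 6 (steps 1–5, then step 10); steps 6–9 form the second branch.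

Three steps most likely to fail:

Step 9 (the new ring expansion). Risks are intermolecular acyl transfer (oligoesters, twenty-membered diolide) and alkyl–oxygen cleavage of the β-lactone.

Step 10 (union cascade). Risks are the facial selectivity at C5, which rests on a conformational argument, and base-induced isomerisation or dehydration of the γ-hydroxy enone. The fallback sets out from 11 and 21 and comes back at 23, then 24. Instead of enolate chemistry under ring control, the enone is activated as an iminium ion with 9-amino-9-deoxy-epi-quinidine or 9-amino-9-deoxy-epi-quinine (20 mol %, the one chosen for the 5S configuration) and PhCO2H (40 mol %) in THF at 25 °C, a known catalyst class for additions of 1,3-dicarbonyl compounds to enones. The C5 face is then chosen by the catalyst (the two pseudo-enantiomers address opposite faces) and no base touches 21. Michael adduct 22 lactonises to 23, which is isolated and checked at C5 before a separate dehydration (TsOH·H2O, 4 Å MS, toluene, 50 °C) to 24. No compound outside the list is made.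

Step 7 (asymmetric β-lactone formation). Enals are a thinly documented aldehyde class for this cyclocondensation; acrolein may polymerise or take up the amine in a conjugate sense, and the sense of induction is assumed by analogy. The fallback sets out from 16 and comes back at 19. A titanium-enolate acetate aldol (Nagao type) of (4R)-3-acetyl-4-(propan-2-yl)-1,3-thiazolidine-2-thione (TiCl4, iPr2NEt, CH2Cl2, −78 °C) with 16, using the auxiliary enantiomer that gives the (3S) carbinol, affords (3S)-3-hydroxy-1-[(4R)-4-(propan-2-yl)-2-sulfanylidene-1,3-thiazolidin-3-yl]pent-4-en-1-one F1. LiOH (THF/H2O, 0 °C) releases (3S)-3-hydroxypent-4-enoic acid F2. PhSO2Cl in pyridine at 0 °C (Adam β-lactonisation by carboxyl activation, retention at C3) closes 19.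

## Further compounds

F0 | step 10 | none | none
F1 | step 7 | (3S)-3-hydroxy-1-[(4R)-4-(propan-2-yl)-2-sulfanylidene-1,3-thiazolidin-3-yl]pent-4-en-1-one | C=C[C@@H](O)CC(=O)N1[C@H](C(C)C)CSC1=S
F2 | step 7 | (3S)-3-hydroxypent-4-enoic acid | C=C[C@@H](O)CC(=O)O
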